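**Plan**
- Ring A carries C5–OH, the three-carbon chain on C6 and oxygen on C7 (a 1-hydroxy-2-alkyl-3-oxy arene), and its C8a–O1 and C4a–C4 bonds belong to the pyran ring; a vinylketene and a 1-siloxyalkyne assemble exactly this pattern.
- Retrosynthesis: the C6 ketone is stepped back to a silyl-protected carbinol, then ring A is cut at C8–C8a, C5–C6, C7–C8 and C4a–C5 into a dihydropyranyl diazomethyl ketone and a siloxyalkyne bearing ring B.
- Further cuts: alkyne–carbinol bond (ethynyl Grignard plus ring B propanal), aryl–prenyl bond (Stille), cinnamate C=C (Wittig), acetyl–dihydropyran bond (vinyllithium plus Weinreb amide), gem-dimethyl carbinol (MeMgBr plus keto ester).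
- Forward: the pyran ring is made first (steps 1–3) and carried to the diazo ketone; ring B goes from 5-bromovanillin to the siloxyalkyne; ring A arises last, in step 16; four steps then adjust oxidation level and protecting groups.
- Stereochemistry: the target has no stereocentre and no stereogenic alkene; the carbinol centre of 23–34 is racemic and is erased by the oxidation in step 19.

Key step: step 16

Remark: compounds 23–34 are racemic at the side-chain carbinol carbon, and 29 and 31 would form as diastereomer mixtures, so these centres are written without stereodescriptors.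

**Route**

Step 1
Reactants: 1 ethyl 5-oxohexanoate
Product: 3 6,6-dimethyloxan-2-one, via hydroxy ester 2 (not isolated)
Conditions: MeMgBr (1.05 equiv), THF, −78 to −20 °C; aq. NH4Cl; then TsOH·H2O (cat.), PhMe, 50 °C
Reagents that add atoms: methylmagnesium bromide, C[Mg]Br
Why: Chemoselective Grignard addition to the ketone, which is far more electrophilic than the ethyl ester, gives the tertiary carbinol, and acid-catalysed lactonisation then closes the six-membered ring with loss of ethanol.

Step 2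
Reactants: 3 6,6-dimethyloxan-2-one
Product: 4 6,6-dimethyloxan-2-ol (racemic lactol)
Conditions: i-Bu2AlH (1.1 equiv), CH2Cl2, −78 °C; aq. KNaC4H4O6
Reagents that add atoms: none
Why: Partial hydride reduction of a lactone at low temperature stops at the aluminium lactolate, which gives the lactol on work-up.

Step 3
Reactants: 4 6,6-dimethyloxan-2-ol
Product: 6 2,2-dimethyl-3,4-dihydro-2H-pyran, via anomeric mesylate 5 (not isolated)
Conditions: MsCl, Et3N, CH2Cl2, 0 to 40 °C; distillation
Reagents that add atoms: none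
Why: Sulfonylation of the anomeric hydroxyl and amine-promoted elimination through the oxocarbenium ion is a standard lactol-to-cyclic-enol-ether dehydration, and only C3 carries a hydrogen that can be lost.

Step 4
Reactants: 6 2,2-dimethyl-3,4-dihydro-2H-pyran; 7 N-methoxy-N-methylacetamide
Product: 10 1-(6,6-dimethyl-5,6-dihydro-4H-pyran-2-yl)ethan-1-one, via vinyllithium 8 (not isolated), via tetrahedral adduct 9 (not isolated)
Conditions: t-BuLi, THF–pentane, −78 to 0 °C; then 7, −78 to 0 °C; aq. NH4Cl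
Reagents that add atoms: none
Why: Oxygen-directed vinylic lithiation of a cyclic enol ether at its α-carbon followed by Weinreb ketone synthesis, in which the chelated adduct 9 prevents a second addition.

Step 5
Reactants: 10 1-(6,6-dimethyl-5,6-dihydro-4H-pyran-2-yl)ethan-1-one
Product: 12 2-diazo-1-(6,6-dimethyl-5,6-dihydro-4H-pyran-2-yl)ethan-1-one, via trifluoroacetyl diketone 11 (not isolated)
Conditions: LiN(SiMe3)2, THF, −78 °C; CF3CO2CH2CF3; then MsN3, Et3N, H2O, MeCN, rt
Reagents that add atoms: methanesulfonyl azide, CS(=O)(=O)N=[N+]=[N-]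
Why: Detrifluoroacetylative diazo transfer (kinetic enolate trifluoroacetylation at the methyl group, then sulfonyl azide transfer with loss of the trifluoroacetyl group) is the standard way to diazomethyl ketones from α,β-unsaturated methyl ketones.

Step 6
Reactants: 13 5-bromovanillin
Product: 14 3-bromo-4,5-dihydroxybenzaldehyde
Conditions: AlCl3, pyridine, CH2Cl2, reflux; aq. HCl
Reagents that add atoms: none
Why: AlCl3 chelates the ortho-hydroxy methoxy unit and pyridine removes the activated methyl group by SN2 attack, a standard demethylation of vanillin-type ethers that leaves the bromide and the aldehyde alone.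

Step 7
Reactants: 14 3-bromo-4,5-dihydroxybenzaldehyde
Product: 15 3-bromo-5-hydroxy-4-methoxybenzaldehyde
Conditions: MeI (1.1 equiv), Li2CO3, DMF, 40 °C
Reagents that add atoms: iodomethane, CI
Why: Williamson etherification under weak-base control, in which the 4-hydroxyl (para to the formyl group, ortho to bromine) is the more acidic one, so that Li2CO3 forms only its phenoxide and methylation stops at the 4-methyl ether.

Step 8
Reactants: 15 3-bromo-5-hydroxy-4-methoxybenzaldehyde
Product: 16 3-bromo-4-methoxy-5-(triisopropylsilyloxy)benzaldehyde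
Conditions: i-Pr3SiCl, imidazole, DMF, rt
Reagents that add atoms: triisopropylsilyl chloride, CC(C)[Si](Cl)(C(C)C)C(C)C
Why: Imidazole-promoted silylation of a phenol, with the bulky triisopropylsilyl ether chosen to survive the organometallic, hydride and alkoxide conditions up to step 19.

Step 9
Reactants: 16 3-bromo-4-methoxy-5-(triisopropylsilyloxy)benzaldehyde
Product: 17 4-methoxy-3-(3-methylbut-2-enyl)-5-(triisopropylsilyloxy)benzaldehyde
Conditions: Me2C=CHCH2SnBu3, Pd(PPh3)4 (5 mol %), DMF, 90 °C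
Reagents that add atoms: tributyl(3-methylbut-2-enyl)stannane, CCCC[Sn](CCCC)(CCCC)CC=C(C)C
Why: Stille coupling, in which oxidative addition of the aryl bromide to zerovalent palladium, transmetallation of the allylic stannane and reductive elimination at the less substituted allyl terminus give the linear prenyl arene while the aldehyde and silyl ether are tolerated.

Step 10
Reactants: 17 4-methoxy-3-(3-methylbut-2-enyl)-5-(triisopropylsilyloxy)benzaldehyde
Product: 18 ethyl (E)-3-[4-methoxy-3-(3-methylbut-2-enyl)-5-(triisopropylsilyloxy)phenyl]prop-2-enoate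
Conditions: Ph3P=CHCO2Et, PhMe, 80 °C
Reagents that add atoms: ethyl (triphenylphosphoranylidene)acetate, CCOC(=O)C=P(c1ccccc1)(c1ccccc1)c1ccccc1
Why: Wittig olefination with a stabilised ylide, which gives the E-cinnamate.

Step 11
Reactants: 18 ethyl (E)-3-[4-methoxy-3-(3-methylbut-2-enyl)-5-(triisopropylsilyloxy)phenyl]prop-2-enoate
Product: 19 ethyl 3-[4-methoxy-3-(3-methylbut-2-enyl)-5-(triisopropylsilyloxy)phenyl]propanoate
Conditions: Cu(OAc)2·H2O (3 mol %), 1,2-bis(diphenylphosphino)benzene (3 mol %), (EtO)2MeSiH, t-BuOH, PhMe, rt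
Reagents that add atoms: none
Why: Copper hydride conjugate reduction, in which the phosphine-ligated copper hydride adds only to the polarised enoate C=C, so that the unactivated trisubstituted prenyl alkene is not touched.

Step 12
Reactants: 19 ethyl 3-[4-methoxy-3-(3-methylbut-2-enyl)-5-(triisopropylsilyloxy)phenyl]propanoate
Product: 21 3-[4-methoxy-3-(3-methylbut-2-enyl)-5-(triisopropylsilyloxy)phenyl]propanal, via aluminium hemiacetal 20 (not isolated)
Conditions: i-Bu2AlH (1.05 equiv), CH2Cl2, −78 °C; MeOH, then aq. KNaC4H4O6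
Reagents that add atoms: none
Why: Partial reduction of an ester to the aldehyde, possible because the tetrahedral aluminium hemiacetal 20 persists at −78 °C until work-up.

Step 13
Reactants: 21 3-[4-methoxy-3-(3-methylbut-2-enyl)-5-(triisopropylsilyloxy)phenyl]propanal; 22 ethynylmagnesium bromide
Product: 23 5-[4-methoxy-3-(3-methylbut-2-enyl)-5-(triisopropylsilyloxy)phenyl]pent-1-yn-3-ol (racemic)
Conditions: THF, 0 °C; aq. NH4Cl
Reagents that add atoms: none
Why: 1,2-Addition of an alkynyl Grignard reagent to an aldehyde, giving a racemic carbinol whose centre is of no consequence because it becomes the ketone carbon in step 19.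

Step 14
Reactants: 23 5-[4-methoxy-3-(3-methylbut-2-enyl)-5-(triisopropylsilyloxy)phenyl]pent-1-yn-3-ol
Product: 24 3-(triethylsilyloxy)-5-[4-methoxy-3-(3-methylbut-2-enyl)-5-(triisopropylsilyloxy)phenyl]pent-1-yne (racemic)
Conditions: Et3SiCl, imidazole, CH2Cl2, 0 °C to rt
Reagents that add atoms: chlorotriethylsilane, CC[Si](Cl)(CC)CC
Why: Standard silylation of a secondary alcohol, the triethylsilyl ether being chosen because buffered HF can later remove it in the presence of aryl silyl ethers.

Step 15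
Reactants: 24 3-(triethylsilyloxy)-5-[4-methoxy-3-(3-methylbut-2-enyl)-5-(triisopropylsilyloxy)phenyl]pent-1-yne
Product: 27 3-(triethylsilyloxy)-5-[4-methoxy-3-(3-methylbut-2-enyl)-5-(triisopropylsilyloxy)phenyl]-1-(triisopropylsilyloxy)pent-1-yne (racemic), via lithium acetylide 25 (not isolated), via lithium ynolate 26 (not isolated)
Conditions: n-BuLi, THF, −78 °C; t-BuOOLi (from t-BuOOH and LiN(SiMe3)2), −78 to 0 °C; then i-Pr3SiOTf, −78 to 0 °C
Reagents that add atoms: tert-butyl hydroperoxide, CC(C)(C)OO; triisopropylsilyl trifluoromethanesulfonate, CC(C)[Si](OS(=O)(=O)C(F)(F)F)(C(C)C)C(C)C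
Why: Electrophilic oxygenation of a lithium acetylide by lithium tert-butyl peroxide gives the lithium ynolate, which the bulky silyl triflate traps on oxygen, the established one-flask conversion of terminal alkynes into 1-siloxyalkynes.

Step 16
Reactants: 12 2-diazo-1-(6,6-dimethyl-5,6-dihydro-4H-pyran-2-yl)ethan-1-one; 27 3-(triethylsilyloxy)-5-[4-methoxy-3-(3-methylbut-2-enyl)-5-(triisopropylsilyloxy)phenyl]-1-(triisopropylsilyloxy)pent-1-yne
Product: 32 6-{1-(triethylsilyloxy)-3-[4-methoxy-3-(3-methylbut-2-enyl)-5-(triisopropylsilyloxy)phenyl]propyl}-2,2-dimethyl-7-(triisopropylsilyloxy)chroman-5-ol (racemic), via vinylketene 28 (not isolated), via vinylcyclobutenone 29 (not isolated), via dienylketene 30 (not isolated), via cyclohexadienone 31 (not isolated)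
Conditions: hν (medium-pressure Hg lamp, Pyrex filter), ClCH2CH2Cl, rt; then 80 °C; 12 in slight excess
Reagents that add atoms: none
Why: Photolysis expels N2 and the dihydropyranyl group migrates to the carbene carbon (Wolff rearrangement, C8–C8a) to give vinylketene 28, whose C=C adds the electron-rich siloxyalkyne in a polar, stepwise [2+2] cycloaddition (C5–C6 and C7–C8) to give 4-vinylcyclobutenone 29. Heating drives the strain-releasing 4π electrocyclic opening of 29 to dienylketene 30, which closes ring A by a thermal disrotatory 6π electrocyclisation (C4a–C5) onto the β-carbon of the enol ether, and dienone 31 tautomerises to the phenol. The closest known reaction type is the photochemical Danheiser benzannulation of α,β-unsaturated diazomethyl ketones with 1-siloxyalkynes to resorcinol monosilyl ethers, applied here to a diazo ketone whose alkene is part of a cyclic enol ether. No stereocentre is created, since the sp3 centres of 29 and 31 vanish on aromatisation and the carbinol centre is only carried along. The one selectivity needed is the regiochemistry of the [2+2] addition, and the polarisation of the siloxyalkyne secures it: the carbon remote from oxygen is nucleophilic and bonds to the electrophilic ketene carbonyl carbon, which puts the chain on C6 between the two oxygens and the silyloxy group on C7. Pyrex-filtered light is chosen so that mainly the diazo ketone absorbs, and the diazo ketone is the partner used in excess because the alkyne is the more valuable one.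

Step 17
Reactants: 32 6-{1-(triethylsilyloxy)-3-[4-methoxy-3-(3-methylbut-2-enyl)-5-(triisopropylsilyloxy)phenyl]propyl}-2,2-dimethyl-7-(triisopropylsilyloxy)chroman-5-ol
Product: 33 5-(tert-butyldimethylsilyloxy)-6-{1-(triethylsilyloxy)-3-[4-methoxy-3-(3-methylbut-2-enyl)-5-(triisopropylsilyloxy)phenyl]propyl}-2,2-dimethyl-7-(triisopropylsilyloxy)chroman (racemic)
Conditions: t-BuMe2SiOTf, 2,6-lutidine, CH2Cl2, −78 to 0 °C
Reagents that add atoms: tert-butyldimethylsilyl trifluoromethanesulfonate, CC(C)(C)[Si](C)(C)OS(=O)(=O)C(F)(F)F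
Why: Silylation of the hindered C5 phenol with a reactive silyl triflate and a hindered base, which masks the phenol against quinone-methide formation and oxidation in the next two steps.

Step 18
Reactants: 33 5-(tert-butyldimethylsilyloxy)-6-{1-(triethylsilyloxy)-3-[4-methoxy-3-(3-methylbut-2-enyl)-5-(triisopropylsilyloxy)phenyl]propyl}-2,2-dimethyl-7-(triisopropylsilyloxy)chroman
Product: 34 1-[5-(tert-butyldimethylsilyloxy)-2,2-dimethyl-7-(triisopropylsilyloxy)chroman-6-yl]-3-[4-methoxy-3-(3-methylbut-2-enyl)-5-(triisopropylsilyloxy)phenyl]propan-1-ol (racemic)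
Conditions: HF·pyridine, excess pyridine, THF, 0 °C to rt
Reagents that add atoms: none
Why: Selective desilylation under weakly acidic fluoride conditions, where the alkyl triethylsilyl ether is cleaved while the bulkier aryl silyl ethers persist, and where the pyridine buffer keeps the electron-rich benzylic C–O bond from ionising.

Step 19
Reactants: 34 1-[5-(tert-butyldimethylsilyloxy)-2,2-dimethyl-7-(triisopropylsilyloxy)chroman-6-yl]-3-[4-methoxy-3-(3-methylbut-2-enyl)-5-(triisopropylsilyloxy)phenyl]propan-1-ol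
Product: 35 1-[5-(tert-butyldimethylsilyloxy)-2,2-dimethyl-7-(triisopropylsilyloxy)chroman-6-yl]-3-[4-methoxy-3-(3-methylbut-2-enyl)-5-(triisopropylsilyloxy)phenyl]propan-1-one
Conditions: Dess–Martin periodinane, NaHCO3, CH2Cl2, rt
Reagents that add atoms: none
Why: Dess–Martin oxidation of a hindered secondary benzylic alcohol under buffered, non-acidic conditions that leave the prenyl alkene and the aryl silyl ethers intact.

Step 20
Reactants: 35 1-[5-(tert-butyldimethylsilyloxy)-2,2-dimethyl-7-(triisopropylsilyloxy)chroman-6-yl]-3-[4-methoxy-3-(3-methylbut-2-enyl)-5-(triisopropylsilyloxy)phenyl]propan-1-one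
Product: 36 1-(5,7-dihydroxy-2,2-dimethylchroman-6-yl)-3-[3-hydroxy-4-methoxy-5-(3-methylbut-2-enyl)phenyl]propan-1-one (target)
Conditions: Bu4NF, AcOH, THF, 0 °C to rt
Reagents that add atoms: none
Why: Fluoride-mediated desilylation, fast for aryl silyl ethers because phenoxide is a good leaving group from silicon, with acetic acid buffering to protect the 2,6-dihydroxyaryl ketone.

**Compound list**

1 | ethyl 5-oxohexanoate | CCOC(=O)CCCC(C)=O | starting material
2 | ethyl 5-hydroxy-5-methylhexanoate | CCOC(=O)CCCC(C)(C)O | intermediate (not isolated)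
3 | 6,6-dimethyloxan-2-one | CC1(C)CCCC(=O)O1 | intermediate
4 | 6,6-dimethyloxan-2-ol (racemic) | CC1(C)CCCC(O)O1 | intermediate
5 | 6,6-dimethyloxan-2-yl methanesulfonate (racemic) | CC1(C)CCCC(OS(C)(=O)=O)O1 | intermediate (not isolated)
6 | 2,2-dimethyl-3,4-dihydro-2H-pyran | CC1(C)CCC=CO1 | intermediate
7 | N-methoxy-N-methylacetamide | CON(C)C(C)=O | starting material
8 | (6,6-dimethyl-5,6-dihydro-4H-pyran-2-yl)lithium | [Li]C1=CCCC(C)(C)O1 | intermediate (not isolated)
9 | lithium 1-(6,6-dimethyl-5,6-dihydro-4H-pyran-2-yl)-1-[methoxy(methyl)amino]ethan-1-olate (racemic) | CON(C)C(C)(O[Li])C1=CCCC(C)(C)O1 | intermediate (not isolated)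
10 | 1-(6,6-dimethyl-5,6-dihydro-4H-pyran-2-yl)ethan-1-one | CC(=O)C1=CCCC(C)(C)O1 | intermediate
11 | 1-(6,6-dimethyl-5,6-dihydro-4H-pyran-2-yl)-4,4,4-trifluorobutane-1,3-dione | O=C(CC(=O)C(F)(F)F)C1=CCCC(C)(C)O1 | intermediate (not isolated)
12 | 2-diazo-1-(6,6-dimethyl-5,6-dihydro-4H-pyran-2-yl)ethan-1-one | [N-]=[N+]=CC(=O)C1=CCCC(C)(C)O1 | intermediate
13 | 5-bromovanillin (3-bromo-4-hydroxy-5-methoxybenzaldehyde) | O=Cc1cc(Br)c(O)c(OC)c1 | starting material
14 | 3-bromo-4,5-dihydroxybenzaldehyde | O=Cc1cc(Br)c(O)c(O)c1 | intermediate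
15 | 3-bromo-5-hydroxy-4-methoxybenzaldehyde | O=Cc1cc(Br)c(OC)c(O)c1 | intermediate
16 | 3-bromo-4-methoxy-5-(triisopropylsilyloxy)benzaldehyde | O=Cc1cc(Br)c(OC)c(O[Si](C(C)C)(C(C)C)C(C)C)c1 | intermediate
17 | 4-methoxy-3-(3-methylbut-2-enyl)-5-(triisopropylsilyloxy)benzaldehyde | O=Cc1cc(CC=C(C)C)c(OC)c(O[Si](C(C)C)(C(C)C)C(C)C)c1 | intermediate
18 | ethyl (E)-3-[4-methoxy-3-(3-methylbut-2-enyl)-5-(triisopropylsilyloxy)phenyl]prop-2-enoate | CCOC(=O)/C=C/c1cc(CC=C(C)C)c(OC)c(O[Si](C(C)C)(C(C)C)C(C)C)c1 | intermediate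
19 | ethyl 3-[4-methoxy-3-(3-methylbut-2-enyl)-5-(triisopropylsilyloxy)phenyl]propanoate | CCOC(=O)CCc1cc(CC=C(C)C)c(OC)c(O[Si](C(C)C)(C(C)C)C(C)C)c1 | intermediate
20 | diisobutylaluminium 1-ethoxy-3-[4-methoxy-3-(3-methylbut-2-enyl)-5-(triisopropylsilyloxy)phenyl]propan-1-olate (racemic) | CCOC(O[Al](CC(C)C)CC(C)C)CCc1cc(CC=C(C)C)c(OC)c(O[Si](C(C)C)(C(C)C)C(C)C)c1 | intermediate (not isolated)
21 | 3-[4-methoxy-3-(3-methylbut-2-enyl)-5-(triisopropylsilyloxy)phenyl]propanal | O=CCCc1cc(CC=C(C)C)c(OC)c(O[Si](C(C)C)(C(C)C)C(C)C)c1 | intermediate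
22 | ethynylmagnesium bromide | C#C[Mg]Br | starting material
23 | 5-[4-methoxy-3-(3-methylbut-2-enyl)-5-(triisopropylsilyloxy)phenyl]pent-1-yn-3-ol (racemic) | C#CC(O)CCc1cc(CC=C(C)C)c(OC)c(O[Si](C(C)C)(C(C)C)C(C)C)c1 | intermediate
24 | 3-(triethylsilyloxy)-5-[4-methoxy-3-(3-methylbut-2-enyl)-5-(triisopropylsilyloxy)phenyl]pent-1-yne (racemic) | C#CC(O[Si](CC)(CC)CC)CCc1cc(CC=C(C)C)c(OC)c(O[Si](C(C)C)(C(C)C)C(C)C)c1 | intermediate
25 | {3-(triethylsilyloxy)-5-[4-methoxy-3-(3-methylbut-2-enyl)-5-(triisopropylsilyloxy)phenyl]pent-1-yn-1-yl}lithium (racemic) | [Li]C#CC(O[Si](CC)(CC)CC)CCc1cc(CC=C(C)C)c(OC)c(O[Si](C(C)C)(C(C)C)C(C)C)c1 | intermediate (not isolated)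
26 | lithium 3-(triethylsilyloxy)-5-[4-methoxy-3-(3-methylbut-2-enyl)-5-(triisopropylsilyloxy)phenyl]pent-1-yn-1-olate (racemic) | [Li]OC#CC(O[Si](CC)(CC)CC)CCc1cc(CC=C(C)C)c(OC)c(O[Si](C(C)C)(C(C)C)C(C)C)c1 | intermediate (not isolated)
27 | 3-(triethylsilyloxy)-5-[4-methoxy-3-(3-methylbut-2-enyl)-5-(triisopropylsilyloxy)phenyl]-1-(triisopropylsilyloxy)pent-1-yne (racemic) | CC(C)[Si](OC#CC(O[Si](CC)(CC)CC)CCc1cc(CC=C(C)C)c(OC)c(O[Si](C(C)C)(C(C)C)C(C)C)c1)(C(C)C)C(C)C | intermediate
28 | 2-(6,6-dimethyl-5,6-dihydro-4H-pyran-2-yl)ethen-1-one | O=C=CC1=CCCC(C)(C)O1 | intermediate (not isolated)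
29 | 4-(6,6-dimethyl-5,6-dihydro-4H-pyran-2-yl)-2-{1-(triethylsilyloxy)-3-[4-methoxy-3-(3-methylbut-2-enyl)-5-(triisopropylsilyloxy)phenyl]propyl}-3-(triisopropylsilyloxy)cyclobut-2-en-1-one (diastereomer mixture) | O=C1C(C(O[Si](CC)(CC)CC)CCc2cc(CC=C(C)C)c(OC)c(O[Si](C(C)C)(C(C)C)C(C)C)c2)=C(O[Si](C(C)C)(C(C)C)C(C)C)C1C3=CCCC(C)(C)O3 | intermediate (not isolated)
30 | 4-(6,6-dimethyl-5,6-dihydro-4H-pyran-2-yl)-2-{1-(triethylsilyloxy)-3-[4-methoxy-3-(3-methylbut-2-enyl)-5-(triisopropylsilyloxy)phenyl]propyl}-3-(triisopropylsilyloxy)buta-1,3-dien-1-one (racemic) | O=C=C(C(O[Si](CC)(CC)CC)CCc1cc(CC=C(C)C)c(OC)c(O[Si](C(C)C)(C(C)C)C(C)C)c1)C(O[Si](C(C)C)(C(C)C)C(C)C)=CC2=CCCC(C)(C)O2 | intermediate (not isolated)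
31 | 6-{1-(triethylsilyloxy)-3-[4-methoxy-3-(3-methylbut-2-enyl)-5-(triisopropylsilyloxy)phenyl]propyl}-2,2-dimethyl-7-(triisopropylsilyloxy)-2,3,4,4a-tetrahydro-5H-chromen-5-one (diastereomer mixture) | O=C1C(C(O[Si](CC)(CC)CC)CCc2cc(CC=C(C)C)c(OC)c(O[Si](C(C)C)(C(C)C)C(C)C)c2)=C(O[Si](C(C)C)(C(C)C)C(C)C)C=C3OC(C)(C)CCC13 | intermediate (not isolated)
32 | 6-{1-(triethylsilyloxy)-3-[4-methoxy-3-(3-methylbut-2-enyl)-5-(triisopropylsilyloxy)phenyl]propyl}-2,2-dimethyl-7-(triisopropylsilyloxy)chroman-5-ol (racemic) | CC1(C)CCc2c(O)c(C(O[Si](CC)(CC)CC)CCc3cc(CC=C(C)C)c(OC)c(O[Si](C(C)C)(C(C)C)C(C)C)c3)c(O[Si](C(C)C)(C(C)C)C(C)C)cc2O1 | intermediate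
33 | 5-(tert-butyldimethylsilyloxy)-6-{1-(triethylsilyloxy)-3-[4-methoxy-3-(3-methylbut-2-enyl)-5-(triisopropylsilyloxy)phenyl]propyl}-2,2-dimethyl-7-(triisopropylsilyloxy)chroman (racemic) | CC1(C)CCc2c(O[Si](C)(C)C(C)(C)C)c(C(O[Si](CC)(CC)CC)CCc3cc(CC=C(C)C)c(OC)c(O[Si](C(C)C)(C(C)C)C(C)C)c3)c(O[Si](C(C)C)(C(C)C)C(C)C)cc2O1 | intermediate
34 | 1-[5-(tert-butyldimethylsilyloxy)-2,2-dimethyl-7-(triisopropylsilyloxy)chroman-6-yl]-3-[4-methoxy-3-(3-methylbut-2-enyl)-5-(triisopropylsilyloxy)phenyl]propan-1-ol (racemic) | CC1(C)CCc2c(O[Si](C)(C)C(C)(C)C)c(C(O)CCc3cc(CC=C(C)C)c(OC)c(O[Si](C(C)C)(C(C)C)C(C)C)c3)c(O[Si](C(C)C)(C(C)C)C(C)C)cc2O1 | intermediate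
35 | 1-[5-(tert-butyldimethylsilyloxy)-2,2-dimethyl-7-(triisopropylsilyloxy)chroman-6-yl]-3-[4-methoxy-3-(3-methylbut-2-enyl)-5-(triisopropylsilyloxy)phenyl]propan-1-one | CC1(C)CCc2c(O[Si](C)(C)C(C)(C)C)c(C(=O)CCc3cc(CC=C(C)C)c(OC)c(O[Si](C(C)C)(C(C)C)C(C)C)c3)c(O[Si](C(C)C)(C(C)C)C(C)C)cc2O1 | intermediate
36 | 1-(5,7-dihydroxy-2,2-dimethylchroman-6-yl)-3-[3-hydroxy-4-methoxy-5-(3-methylbut-2-enyl)phenyl]propan-1-one (CNP0408176.0) | COc1c(O)cc(CCC(=O)c2c(O)cc3c(c2O)CCC(C)(C)O3)cc1CC=C(C)C | target

**Step count**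
Total: 20 steps. Longest linear sequence: 15 steps (13 to 36, steps 6–20); the diazo ketone arm adds 5 steps (1 to 12).

**Steps most likely to fail**

Step 16. The photochemical stage may stall: migration of the electron-rich alkenyl group in the Wolff step may be inefficient, ring B and the product phenol may screen the light, and the ketene may be lost to dimerisation or to acylation of the product phenol before it meets the alkyne. The fallback reaches the same vinylketene 28 without light, by 1,4-dehydrochlorination of an unsaturated acid chloride. It sets out from lactone 3. Addition of LiCH2CO2Et (EtOAc, LiN(i-Pr)2, THF, −78 °C) would give the hemiketal ethyl 2-(2-hydroxy-6,6-dimethyloxan-2-yl)acetate F1. Dehydration with catalytic TsOH in toluene would give ethyl 2-(6,6-dimethyloxan-2-ylidene)acetate F2, either alkene isomer being usable. Saponification with LiOH would give 2-(6,6-dimethyloxan-2-ylidene)acetic acid F3, and 1-chloro-N,N,2-trimethylprop-1-en-1-amine would convert it under neutral conditions into 2-(6,6-dimethyloxan-2-ylidene)acetyl chloride F4. Slow addition of F4 to Et3N and siloxyalkyne 27 in toluene at rt, then 80 °C, should generate 28 by γ-deprotonation of the acylammonium ion. From 28 the sequence runs through 29, 30 and 31 as before and rejoins the route at phenol 32.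

Step 15. Oxygen transfer from the peroxide to the hindered, inductively deactivated acetylide may be incomplete, and tert-butoxide or peroxide may attack the silyl ethers during the warm-up. The fallback makes lithium ynolate 26 by Kowalski ester homologation and sets out from aldehyde 17. Wittig reaction with ethyl 2-oxo-3-(triphenylphosphoranylidene)propanoate would give ethyl (E)-4-[4-methoxy-3-(3-methylbut-2-enyl)-5-(triisopropylsilyloxy)phenyl]-2-oxobut-3-enoate F5. Conjugate transfer hydrogenation with Hantzsch ester (PhMe, 60 °C) would give ethyl 4-[4-methoxy-3-(3-methylbut-2-enyl)-5-(triisopropylsilyloxy)phenyl]-2-oxobutanoate F6. NaBH4 in EtOH at −40 °C would reduce the keto group to give ethyl 2-hydroxy-4-[4-methoxy-3-(3-methylbut-2-enyl)-5-(triisopropylsilyloxy)phenyl]butanoate F7. Et3SiCl and imidazole would give ethyl 4-[4-methoxy-3-(3-methylbut-2-enyl)-5-(triisopropylsilyloxy)phenyl]-2-(triethylsilyloxy)butanoate F8. Treatment with LiCHBr2 (from CH2Br2 and lithium 2,2,6,6-tetramethylpiperidide, THF, −78 °C), then LiN(SiMe3)2 and n-BuLi, would pass through the dibromo enolate lithium 1,1-dibromo-3-(triethylsilyloxy)-5-[4-methoxy-3-(3-methylbut-2-enyl)-5-(triisopropylsilyloxy)phenyl]pent-1-en-2-olate F9. Bromine–lithium exchange and 1,2-shift of the silyloxyalkyl group in F9 give ynolate 26, which i-Pr3SiOTf converts into 27 as in step 15.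

Step 18. The crowded triethylsilyl ether may be cleaved too slowly, so that the benzylic C–O bond of the very electron-rich arene ionises (elimination or quinone-methide chemistry) or an aryl silyl ether is lost first. The fallback gives up the selective deprotection and sets out from 33. Bu4NF buffered with AcOH (THF, 0 °C) would remove all four silyl groups and give the tetraol 6-{1-hydroxy-3-[3-hydroxy-4-methoxy-5-(3-methylbut-2-enyl)phenyl]propyl}-2,2-dimethylchroman-5,7-diol F10, to be handled without acid. DDQ (1 equiv, dioxane, rt) should then oxidise the ortho-hydroxybenzylic alcohol chemoselectively, by hydride abstraction assisted by the ortho and para oxygen substituents, and stop at the deactivated aryl ketone. This arrives directly at target 36.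

Further compounds
F1 | step 16 | ethyl 2-(2-hydroxy-6,6-dimethyloxan-2-yl)acetate (racemic) | CCOC(=O)CC1(O)CCCC(C)(C)O1
F2 | step 16 | ethyl 2-(6,6-dimethyloxan-2-ylidene)acetate (alkene geometry not defined) | CCOC(=O)C=C1CCCC(C)(C)O1
F3 | step 16 | 2-(6,6-dimethyloxan-2-ylidene)acetic acid (alkene geometry not defined) | OC(=O)C=C1CCCC(C)(C)O1
F4 | step 16 | 2-(6,6-dimethyloxan-2-ylidene)acetyl chloride (alkene geometry not defined) | ClC(=O)C=C1CCCC(C)(C)O1
F5 | step 15 | ethyl (E)-4-[4-methoxy-3-(3-methylbut-2-enyl)-5-(triisopropylsilyloxy)phenyl]-2-oxobut-3-enoate | CCOC(=O)C(=O)/C=C/c1cc(CC=C(C)C)c(OC)c(O[Si](C(C)C)(C(C)C)C(C)C)c1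
F6 | step 15 | ethyl 4-[4-methoxy-3-(3-methylbut-2-enyl)-5-(triisopropylsilyloxy)phenyl]-2-oxobutanoate | CCOC(=O)C(=O)CCc1cc(CC=C(C)C)c(OC)c(O[Si](C(C)C)(C(C)C)C(C)C)c1
F7 | step 15 | ethyl 2-hydroxy-4-[4-methoxy-3-(3-methylbut-2-enyl)-5-(triisopropylsilyloxy)phenyl]butanoate (racemic) | CCOC(=O)C(O)CCc1cc(CC=C(C)C)c(OC)c(O[Si](C(C)C)(C(C)C)C(C)C)c1
F8 | step 15 | ethyl 4-[4-methoxy-3-(3-methylbut-2-enyl)-5-(triisopropylsilyloxy)phenyl]-2-(triethylsilyloxy)butanoate (racemic) | CCOC(=O)C(O[Si](CC)(CC)CC)CCc1cc(CC=C(C)C)c(OC)c(O[Si](C(C)C)(C(C)C)C(C)C)c1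
F9 | step 15 | lithium 1,1-dibromo-3-(triethylsilyloxy)-5-[4-methoxy-3-(3-methylbut-2-enyl)-5-(triisopropylsilyloxy)phenyl]pent-1-en-2-olate (racemic) | [Li]OC(=C(Br)Br)C(O[Si](CC)(CC)CC)CCc1cc(CC=C(C)C)c(OC)c(O[Si](C(C)C)(C(C)C)C(C)C)c1
F10 | step 18 | 6-{1-hydroxy-3-[3-hydroxy-4-methoxy-5-(3-methylbut-2-enyl)phenyl]propyl}-2,2-dimethylchroman-5,7-diol (racemic) | CC1(C)CCc2c(O)c(C(O)CCc3cc(CC=C(C)C)c(OC)c(O)c3)c(O)cc2O1
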